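Follow the intermediate through its exits, and count substrate as the fraction left.

in all of them: substrate 0.056 M; partner 0.700 equiv

| charge | time | remark |
|---|---|---|
| green | 25 h | plug flow through a tube for 25 h, no back-mixing |
| amber |  | one stirred flow tank at steady state, fed with the mixture as stated, mean residence time 25 h |
| violet | 25 h | everything together in a closed stirred flask, run for 25 h |
| grey |  | a single well-mixed tank run continuously and read at steady state, 125 h in it on average |

1. the set-up with the highest share of target in all that became target or side product, at the outlet or at the end ("none" if the first two lie within 2 percentage points) (green / amber / violet / grey / none)
2. share of target in all that became target or side product, at the outlet or at the end, green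
3. share of target in all that became target or side product, at the outlet or at the end, amber
4. share of target in all that became target or side product, at the outlet or at the end, violet
5. share of target in all that became target or side product, at the outlet or at the end, grey

    substrate + intermediate → side product (k1 = 11 M⁻¹ h⁻¹)
    substrate + partner ⇌ intermediate (K2 = 65 M⁻¹, k2 = 3.6 M⁻¹ h⁻¹)
    intermediate ⇌ target + released group (K3 = 0.0094 M, k3 = 0.16 h⁻¹)
    released group → by-product carried off (k4 = 0.086 h⁻¹)

- percent here means substrate units held: one side product counts as two
- the stated concentrations are those of everything mixed, before any reaction; amounts are the same in each set-up
- run time (green): 25 h

Take green, whose plug of liquid lives the same history as violet's closed flask. An intermediate moves on to target at 0.16 h⁻¹, or it meets substrate at 11 M⁻¹ h⁻¹ times c(substrate), and that exit costs two units. With c(substrate) as charged, the share, a selectivity in substrate units, starts at 11.5%. It climbs as the fraction left falls, and the two exits carry equal units at the even level 0.00727 M, which is 13.0% of the charge. Summing the share down the fraction left, I reckon target made as the even level times the logarithm of (even level plus charge) over (even level plus c(substrate)). With substrate taken to zero and no target coming back, that gives 28.1% of the charge.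

But target does come back. A released group meets target at 0.16 h⁻¹ over 0.0094 M, times c(target), or it is carried off at 0.086 h⁻¹. These two rates are equal at the return level 0.00505 M, the c(target) at which a released group is as likely to go back as to leave, 9.02% of the charge. On my reckoned curve, target reaches this knee with 0.0243 M of substrate left, 43.4% of the charge. With the released group held steady, the forward exit keeps half of its flow at the knee, and less above it. Halving the even level from there and taking substrate to zero, I reckon target at 22.3% of the charge. By hand I go no further than this level and a choice: grey, a stirred tank like amber, whose 125 h exceeds amber's 25 h.

The forecast names grey too, with 16.5%, 17.6%, 16.5% and 22.4% in the order asked: “Stirred tanks keep substrate low”.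

The simulation gives 15.7%, 17.6%, 15.7% and 22.3% in the same order, so grey leads. Green holds 70.9% as side product, which with its share reads as target at 13.2% of the charge, or 0.00737 M, 1.46 times the return level, where a released group goes back at 0.125 h⁻¹, above the 0.086 h⁻¹ of leaving. Grey holds target at 18.2%, twice the return level, where going back runs at 0.173 h⁻¹.

The constants are invented; what happens was integrated by code.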